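(Readings and results stem from a simulated flask for an exercise; the scatter is artificial.)

| flask | substrate | remark | time |
|---|---|---|---|
| eta | 0.32 M | run made earlier |  |
| gamma | 0.47 M | run made earlier |  |
| flask | 0.63 M |  | 10 h |

| run | time / h | isomer of the product / % | target / % | substrate / % |
|---|---|---|---|---|
| eta | 0.833 | 22 | 61 | 11 |
| eta | 1.33 | 21 | 69 | 9 |
| eta | 2.00 | 20 | 74 | 1 |
| eta | 3.00 | 13 | 79 | 2 |
| eta | 4.00 | 14 | 82 | 4 |
| eta | 6.00 | 6 | 84 | 3 |
| eta | 10.0 | 5 | 89 | 4 |
| gamma | 1.33 | 20 | 69 | 6 |
| gamma | 3.00 | 14 | 77 | 4 |
| gamma | 4.00 | 9 | 81 | 4 |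
| gamma | 6.00 | 6 | 86 | 2 |
| gamma | 8.00 | 4 | 89 | 3 |
| gamma | 10.0 | 4 | 91 | 3 |

(scatter of a reading: 1.5 percentage points)

- ratio of isomer of the product to target at 80 s
- ratio of isomer of the product to target at 10 h

- the earlier runs were read with a standard deviation of 1.5 percentage points
- a reading or a percentage of target counts all its forms, free or not

**The leftover.** At 10 h some isomer of the product still stands beside the target. The eta run, charged at 0.32 M, reads 5% against 89% of the charge, and the gamma run, charged at 0.47 M, reads 4% against 91%, each with a scatter of 1.5 percentage points. So the ratio read is lower in the gamma run than in the eta run. I multiply each ratio by its charge and average the two; this leftover strength is 0.0193 M.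

**The bracket.** From above, I take the gamma reading, 0.0440, as the ceiling for the flask at 0.63 M, since the higher charge has read lower so far. From below, if the leftover strength holds, the flask's ratio is 0.0307. The scatter stops me tightening this by hand, so I commit to the middle, 0.0373.

**The forecast.** It gives 0.42 at 80 s and 0.045 at 10 h, just above my ceiling, holding that “the rates look essentially first-order in the percent scale, with little dependence on concentration”.

**The flask.** It gives 0.371 at 80 s and 0.0368 at 10 h, inside the bracket. The flask's own leftover strength is 0.0232 M, above my 0.0193 M.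

    substrate ⇌ target (K = 2.30, k = 0.0380 min⁻¹)
    substrate ⇌ isomer of the product (K = 2.00, k = 0.0140 min⁻¹)
    target ⇌ isomer of the product (k = 3.90 × 10⁻⁴ min⁻¹)
    substrate ⇌ dormant form (K = 0.340, k = 0.00170 min⁻¹)
    target → over-reaction product (k = 0.00130 min⁻¹)
    crystals ⇌ target, rate k6*(cs6 - [target]) while solid is left; crystals form when [target] > cs6 (solubility = 14.0 mM, k = 0.130 min⁻¹)

**The reason.** Two things act together to hold the flask's ratio down: run without the saturation of target, the flask's ratio at 10 h is 0.972, and run without the isomer falling back to substrate, it is 0.412. Crystals in the flask hold 89.7% of the charge by then.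

**A second flask.** At 0.38 M the leftover strength gives 0.0508; the computed ratio at 10 h is 0.0513.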